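**Bench rule.** Count what one equivalent of partner B buys before you set up a series. The flasks below differ in their charge of partner B, and two earlier runs stand beside them.

| flask | substrate | partner A | partner B | remark | time |
|---|---|---|---|---|---|
| grey | 0.20 M | 1.1 equiv | 1.4 equiv | run made earlier |  |
| blue | 0.20 M | 1.1 equiv | 7.5 equiv | run made earlier |  |
| maple | 0.20 M | 1.10 equiv | 1.00 equiv |  | 15 d |
| elm | 0.20 M | 1.10 equiv | 1.50 equiv |  | 15 d |
| cedar | 0.20 M | 1.10 equiv | 2.50 equiv |  | 15 d |
| birch | 0.20 M | 1.10 equiv | 3.00 equiv |  | 15 d |
| alder | 0.20 M | 1.10 equiv | 5.00 equiv |  | 15 d |

- grey (time / d: target / %, substrate / %): 0.625: 12.0, 79.0; 1.04: 17.5, 71.5; 1.67: 24.7, 64.0; 2.50: 30.4, 57.8; 5.00: 37.3, 50.2; 8.00: 40.2, 47.1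
- blue (time / d: target / %, substrate / %): 1.25: 38.8, 5.0; 2.50: 42.1, 0.9; 4.00: 43.5, 0.1; 5.00: 43.4, 0.2; 6.00: 43.4, 0.3; 8.00: 43.7, 0.8

(each reading ± 0.3 percentage points)

- the numbers in the tables scatter by 0.3 percentage points (one standard deviation)
- "hardly changes" means that all values lie within two and a half points (for a concentration: within two and a half percent of the largest)

- amount of target at the end, in percent of the substrate charged for maple, elm, cedar, birch, alder, in this order
- the course of these numbers from the first flask to the last (rises all the way / hardly changes / rises, then falls / falls, then rises / falls all the way)

**The draw.** After 8.00 d the grey run still held 47.1 % of its substrate, and that level had moved little since 5.00 d, when it read 50.2 %. Treat partner B as the limiting reagent of the grey run. That run then consumed 37.8 % of the substrate per equivalent charged. Call this reading the draw, the share of substrate consumed per equivalent of partner B.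

**Its border.** Multiply the draw by the charge and you have the substrate consumed, but the product has to stay less than the substrate charged. For the blue run it gives 283 %, more than the whole charge, so the rule has stopped working there. The ratio of the grey charge to the share it consumed puts the border at 2.65. Past the border, extra partner B finds no further substrate to claim. The blue run also kept less target per substrate consumed than the grey run, 0.441 against 0.760. Cedar, at 2.50 equiv, is charged with less than the border, and birch, at 3.00 equiv, with more. So my own reckoning, which holds the substrate consumed at the whole charge past the border and lets target per substrate consumed fall with the charge as it does between those two runs, puts the top of the row at or below the border, and it does not separate cedar from birch.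

**The forecast.** It reads 32 %, 43 %, 50 %, 51 % and 48 %, with the course rises, then falls, and concludes that “the yield peaks near 3 equiv”. It therefore parts from my reckoning at the top, giving birch more than cedar, and birch stands above the border.

**The result.** The flasks give 28.1 %, 44.7 %, 56.3 %, 54.1 % and 47.7 %, with the course rises, then falls and cedar highest.

    substrate + partner B → open intermediate (k = 0.0880 L mol⁻¹ h⁻¹)
    partner B + partner A → second intermediate (k = 0.610 L mol⁻¹ h⁻¹)
    open intermediate + second intermediate → target (k = 10.0 L mol⁻¹ h⁻¹)
    2 second intermediate → homo product (k = 9.10 L mol⁻¹ h⁻¹)
    partner A ⇌ dormant form (K = 2.90, k = 0.220 h⁻¹)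

At the end, cedar holds 41.9 % of its substrate as open intermediate. The draw leaves 5.50 % of the substrate in cedar, and the flask holds 1.89 %. In maple the draw leaves 62.2 %, and the flask holds 65.6 %.

The earlier runs and the new flask stem from a simulated flask with made-up constants, noise included.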